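Monday's highest reading of target is 39.0% of the starting material charged, with a scatter of 1.00% of that charge, and my reckoning for Saturday's run starts from it.

| setting | Friday's | Wednesday's | Monday's | Saturday's |
|---|---|---|---|---|
| starting material | 0.100 M | 0.0400 M | 0.100 M | 0.0330 M |
| coupling partner | 0.100 M | 0.0400 M | 0.300 M | 0.0500 M |
| time |  |  |  | 90 min |

- Friday's run (time / min: [target] / M): 4.0: 0.0065; 12: 0.0162; 23: 0.0260; 37: 0.0314; 53: 0.0367; 70: 0.0355; 90: 0.0378
- Wednesday's run (time / min: [target] / M): 4.0: 6 × 10⁻⁴; 12: 0.0055; 23: 0.0066; 37: 0.0102; 53: 0.0129; 70: 0.0153; 90: 0.0163
- Monday's run (time / min: [target] / M): 4.0: 0.0170; 12: 0.0356; 23: 0.0390; 37: 0.0336; 53: 0.0218; 70: 0.0168; 90: 0.0089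

(scatter of a reading: 0.001 M)

- Overall: starting material + coupling partner -> target.
- Constant volume, constant temperature.
- Readings of a species count what is bound in complexes too.
- "The second partner" is coupling partner.
- An order is taken over about fifteen percent of the charge, up and down.

- how the opening rate goes with [starting material] round the charge of the Friday's run: the exponent of the rate at two percent of starting material gone to target (one fixed amount of target, the same in the runs compared)
- how the opening rate goes with [coupling partner] round the charge of the Friday's run: the exponent of the rate at two percent of starting material gone to target
- target in the Saturday's run at 90 min, as a share of the starting material charged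

Monday's target falls to 8.90% by 90 min, so I take it that a second step with coupling partner consumes it. Tripling the coupling partner raises the first reading 2.62-fold, an exponent of 0.875, so I treat both steps as first order in it. In that reckoning coupling partner enters the clock, the working constant of the first step times coupling partner times time, and cancels from the height of the peak.

The bench rule says that with equal constants an intermediate peaks at 36.8%. Near that point I invert it for Monday:

loss ratio = 1 − 2(1 + ln peak share) = 0.883

I can't carry Monday's ratio over unchanged, because Saturday's starting material is 3.03 times thinner than Monday's. In Friday's and Wednesday's runs, each with its two charges equal, the readings nearest a quarter of the charge stand at 23 min and 37 min, a stretch of 1.61-fold, less than the 2.50-fold a fixed constant requires. So I read the working constant of the first step as varying with charge to the power −0.481, which gives a read exponent in starting material of 0.519. I scale Monday's ratio accordingly: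

Saturday's ratio = 0.518; peak share = 49.3%

I carry on with this selectivity factor at a given charge, the loss constant over the working constant of the first step. Monday's highest reading, at 23 min, also gives a working constant of 0.185 M⁻¹ min⁻¹, which I scale to 0.315 M⁻¹ min⁻¹ for Saturday's run, with the reckoned peak at clock 1.36.

Round one, coupling partner held at its charge: clock 1.42, share 49.3%

Round two, 0.0338 M of coupling partner reckoned consumed by the end, its mean level taken over the run: clock 0.940, share 46.4%

The forecast gives exponents of 0.6 in starting material and 1 in coupling partner, and 37.5% for Saturday's run, “right around the maximum”, which is lower than my 46.4%.

The flask gives 46.7% on Saturday, with exponents 0.59 and 1.0.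

    starting material + coupling partner → target + by-product (0.8760 M⁻¹ min⁻¹)
    2 starting material ⇌ idle substrate dimer, settled at all times (76.00 M⁻¹)
    target + coupling partner → side product (0.2370 M⁻¹ min⁻¹)

Saturday's share lies 2.6 percentage points below the peak reckoned from its selectivity factor 0.518. The quarter times of 21.2 min on Friday and 32.5 min on Wednesday give a dilution power of 0.532. Carried to Wednesday's charge, the factor becomes 0.574, with a reckoned peak of 47.3%. Wednesday's last reading, at 90 min, stands below that at 40.8%.

The numbers in the tables come from a simulation for substances that don't exist; noise was put on by code.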